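**Plan**
1. Retrosynthetically, the six phenols come from benzyl ethers, the C1 aroyl group from a secondary carbinol, and the ring A oxygens at C4 and C6 from a C–Br and a C–B bond.
2. Ring A (C3a–C4–C5–C6–C7–C7a) is fused to the five-membered ring at C3a–C7a and oxygenated at C4 and C6, meta to each other. It is cut at C3a–C7a, C4–C5 and C6–C7, which is the pattern a 1,6-diyne tethered through C1–C2–C3 and capped at the future C4 gives with a terminal alkyne, whose substituent ends meta to the cap.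
3. The diyne is cut at C1–C(carbinol) (allenylzinc plus 4-benzyloxybenzaldehyde), at C1–C7a (acetylide plus Weinreb amide) and at C2–C3 (allylic alkylation of an arylacetic ester).
4. Forward: C2–C3 is joined first, then the C1 alkyne and the carbinol arm are attached, then the C3 vinyl group becomes a bromoalkyne. Bromine is the cap because it is installed by dehydrobromination, so the other terminus stays C–H. The five-membered ring and ring A then form together.
5. Stereochemistry: C2 and C3 come from the two chiral catalysts of the allylation; C1 comes from a Noyori reduction, relayed with inversion through the allenylzinc. All three sit on the tether, the cyclisation creates none, and the epimerisable C1–H next to the ketone exists only in the last two steps.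

Key step: step 14

Remark on the chemistry: the SMILES is read as (1R,2R,3R), which places the aroyl group at C1 and the aryl groups at C2 and C3 on the same face of the five-membered ring. The route is laid out for exactly this isomer.

**Route**

Step 1
Reactants: 1 [4-(benzyloxy)phenyl]acetic acid
Product: 2 pentafluorophenyl [4-(benzyloxy)phenyl]acetate
Conditions: C6F5OH, DCC, EtOAc, 0 °C → rt
Reagents that add atoms: pentafluorophenol, Oc1c(F)c(F)c(F)c(F)c1F
Why: Carbodiimide (Steglich-type) esterification gives the active ester that an isothiourea needs to form a C1-ammonium enolate; no stereocentre is involved.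

Step 2
Reactants: 3 3,5-bis(benzyloxy)benzaldehyde
Product: 4 ethyl (2E)-3-[3,5-bis(benzyloxy)phenyl]prop-2-enoate
Conditions: (EtO)2P(O)CH2CO2Et, NaH, THF, 0 °C → rt
Reagents that add atoms: triethyl phosphonoacetate, CCOC(=O)CP(=O)(OCC)OCC
Why: Horner–Wadsworth–Emmons olefination of an aromatic aldehyde with a stabilised phosphonate should be E-selective.

Step 3
Reactants: 4 ethyl (2E)-3-[3,5-bis(benzyloxy)phenyl]prop-2-enoate
Product: 5 (2E)-3-[3,5-bis(benzyloxy)phenyl]prop-2-en-1-ol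
Conditions: i-Bu2AlH (2.5 equiv), CH2Cl2, −78 °C; aq. potassium sodium tartrate
Reagents that add atoms: none
Why: Hydride reduction of the conjugated ester by the aluminium hydride is a 1,2-reduction at low temperature and leaves the alkene and the benzyl ethers alone.

Step 4
Reactants: 5 (2E)-3-[3,5-bis(benzyloxy)phenyl]prop-2-en-1-ol
Product: 6 tert-butyl (2E)-3-[3,5-bis(benzyloxy)phenyl]prop-2-en-1-yl carbonate
Conditions: n-BuLi, THF, −78 °C; Boc2O, −78 → 0 °C
Reagents that add atoms: di-tert-butyl dicarbonate, CC(C)(C)OC(=O)OC(=O)OC(C)(C)C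
Why: O-Acylation of the lithium alkoxide gives the linear allylic carbonate, a standard electrophile for iridium-catalysed allylic substitution that releases only CO2 and tert-butoxide.

Step 5
Reactants: 2 pentafluorophenyl [4-(benzyloxy)phenyl]acetate; 6 tert-butyl (2E)-3-[3,5-bis(benzyloxy)phenyl]prop-2-en-1-yl carbonate
Product: 8 (2S,3R)-2-[4-(benzyloxy)phenyl]-3-[3,5-bis(benzyloxy)phenyl]-N-methoxy-N-methylpent-4-enamide, via pentafluorophenyl ester 7 (not isolated)
Conditions: [Ir(cod)Cl]2 (2 mol%), (S,S,S)-L (4 mol%; L = binaphthyl-2,2′-diyl N,N-bis(1-phenylethyl)phosphoramidite, preformed metallacycle), (S)-benzotetramisole (10 mol%), i-Pr2NEt, THF, rt; then MeNH(OMe)·HCl, i-Pr2NEt, rt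
Reagents that add atoms: N,O-dimethylhydroxylamine hydrochloride, CNOC.Cl
Why: Iridium-catalysed asymmetric allylic alkylation under isothiourea co-catalysis: the iridium phosphoramidite ionises 6 to a π-allyl that is attacked at the aryl-bearing terminus and should fix C3 as R, while benzotetramisole turns 2 into a (Z)-C1-ammonium enolate that reacts anti to the catalyst phenyl group and should fix C2 as S; pentafluorophenoxide rebound releases 7 and aminolysis gives the Weinreb amide without touching either centre, and because each catalyst controls one centre the enantiomer of either is exchanged if the sense of induction proves opposite to the model.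

Step 6
Reactants: 8 (2S,3R)-2-[4-(benzyloxy)phenyl]-3-[3,5-bis(benzyloxy)phenyl]-N-methoxy-N-methylpent-4-enamide
Product: 9 (4S,5R)-4-[4-(benzyloxy)phenyl]-5-[3,5-bis(benzyloxy)phenyl]-1-(trimethylsilyl)hept-6-en-1-yn-3-one
Conditions: Me3SiC≡CH, n-BuLi, THF, −78 °C; then 8, −78 → −20 °C; aq. NH4Cl
Reagents that add atoms: ethynyltrimethylsilane, C#C[Si](C)(C)C
Why: Weinreb ketone synthesis: the lithium acetylide adds once because the chelated tetrahedral intermediate survives until the quench, and the weakly basic acetylide at low temperature should leave the α-aryl centre intact.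

Step 7
Reactants: 9 (4S,5R)-4-[4-(benzyloxy)phenyl]-5-[3,5-bis(benzyloxy)phenyl]-1-(trimethylsilyl)hept-6-en-1-yn-3-one
Product: 10 (3S,4S,5R)-4-[4-(benzyloxy)phenyl]-5-[3,5-bis(benzyloxy)phenyl]-1-(trimethylsilyl)hept-6-en-1-yn-3-ol
Conditions: Ru[(S,S)-TsDPEN](p-cymene) (3 mol%, base-free amido complex), i-PrOH, rt
Reagents that add atoms: none
Why: Noyori asymmetric transfer hydrogenation of an alkynyl ketone: the (S,S)-catalyst delivers hydrogen through the six-membered pericyclic transition state with the alkyne as the π-directing group, which should give the 3S carbinol under catalyst control over the neighbouring centre.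

Step 8
Reactants: 10 (3S,4S,5R)-4-[4-(benzyloxy)phenyl]-5-[3,5-bis(benzyloxy)phenyl]-1-(trimethylsilyl)hept-6-en-1-yn-3-ol
Product: 11 (3S,4S,5R)-4-[4-(benzyloxy)phenyl]-5-[3,5-bis(benzyloxy)phenyl]-1-(trimethylsilyl)hept-6-en-1-yn-3-yl methanesulfonate
Conditions: MsCl, Et3N, CH2Cl2, −78 °C
Reagents that add atoms: methanesulfonyl chloride, CS(=O)(=O)Cl
Why: Mesylation forms only an O–S bond, so the propargylic centre keeps its configuration and becomes the leaving group for oxidative addition.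

Step 9
Reactants: 11 (3S,4S,5R)-4-[4-(benzyloxy)phenyl]-5-[3,5-bis(benzyloxy)phenyl]-1-(trimethylsilyl)hept-6-en-1-yn-3-yl methanesulfonate; 12 4-(benzyloxy)benzaldehyde
Product: 14 (1R,2R,3R,4R)-1,3-bis[4-(benzyloxy)phenyl]-4-[3,5-bis(benzyloxy)phenyl]-2-[(trimethylsilyl)ethynyl]hex-5-en-1-ol, via allenylzinc 13 (not isolated)
Conditions: Pd(OAc)2 (5 mol%), PPh3 (5 mol%), Et2Zn (3 equiv), THF, −78 → −20 °C
Reagents that add atoms: none
Why: Marshall propargylation: zerovalent palladium displaces the mesylate anti (SN2′), transmetalation with retention gives allenylzinc 13, and its addition to 12 through a closed six-membered SE2′ transition state forms the C1–C(carbinol) bond syn to zinc, that is with net inversion at C1, which should set C1 as R and the carbinol centre anti to it (the carbinol configuration is erased later by oxidation).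

Step 10
Reactants: 14 (1R,2R,3R,4R)-1,3-bis[4-(benzyloxy)phenyl]-4-[3,5-bis(benzyloxy)phenyl]-2-[(trimethylsilyl)ethynyl]hex-5-en-1-ol
Product: 15 {[(1R,2R,3R,4R)-1,3-bis[4-(benzyloxy)phenyl]-4-[3,5-bis(benzyloxy)phenyl]-2-[(trimethylsilyl)ethynyl]hex-5-en-1-yl]oxy}triethylsilane
Conditions: Et3SiOTf, 2,6-lutidine, CH2Cl2, −78 → 0 °C
Reagents that add atoms: triethylsilyl trifluoromethanesulfonate, CC[Si](CC)(CC)OS(=O)(=O)C(F)(F)F
Why: Silylation of the hindered secondary benzylic alcohol with the silyl triflate prevents lactol formation with the aldehyde made in the next step.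

Step 11
Reactants: 15 {[(1R,2R,3R,4R)-1,3-bis[4-(benzyloxy)phenyl]-4-[3,5-bis(benzyloxy)phenyl]-2-[(trimethylsilyl)ethynyl]hex-5-en-1-yl]oxy}triethylsilane
Product: 16 (2R,3S,4R,5R)-3,5-bis[4-(benzyloxy)phenyl]-2-[3,5-bis(benzyloxy)phenyl]-5-[(triethylsilyl)oxy]-4-[(trimethylsilyl)ethynyl]pentanal
Conditions: OsO4 (2 mol%), NaIO4 (4 equiv), 2,6-lutidine, 1,4-dioxane–H2O (3:1), rt
Reagents that add atoms: sodium periodate, [Na+].[O-]I(=O)(=O)=O (terminal oxidant; the oxygen is delivered through osmium tetroxide, O=[Os](=O)(=O)=O)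
Why: Lemieux–Johnson cleavage: OsO4 dihydroxylates only the terminal vinyl group (silylalkyne and arenes are inert) and periodate cleaves the diol, with lutidine buffering to protect the silyl ether.

Step 12
Reactants: 16 (2R,3S,4R,5R)-3,5-bis[4-(benzyloxy)phenyl]-2-[3,5-bis(benzyloxy)phenyl]-5-[(triethylsilyl)oxy]-4-[(trimethylsilyl)ethynyl]pentanal
Product: 17 {[(1R,2R,3R,4S)-1,3-bis[4-(benzyloxy)phenyl]-4-[3,5-bis(benzyloxy)phenyl]-6,6-dibromo-2-[(trimethylsilyl)ethynyl]hex-5-en-1-yl]oxy}triethylsilane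
Conditions: CBr4, PPh3, Zn, CH2Cl2, rt (reagent preformed); then crude 16, 0 °C → rt
Reagents that add atoms: carbon tetrabromide, BrC(Br)(Br)Br
Why: Ramirez dibromoolefination (first stage of the Corey–Fuchs sequence) is a neutral Wittig-type reaction, run on the crude aldehyde so that the α-aryl centre C3 has no time to epimerise.

Step 13
Reactants: 17 {[(1R,2R,3R,4S)-1,3-bis[4-(benzyloxy)phenyl]-4-[3,5-bis(benzyloxy)phenyl]-6,6-dibromo-2-[(trimethylsilyl)ethynyl]hex-5-en-1-yl]oxy}triethylsilane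
Product: 18 (1R,2R,3R,4R)-1,3-bis[4-(benzyloxy)phenyl]-4-[3,5-bis(benzyloxy)phenyl]-6-bromo-2-ethynylhex-5-yn-1-ol
Conditions: n-Bu4NF·3H2O (6 equiv), DMF, rt → 60 °C
Reagents that add atoms: none
Why: Fluoride-mediated E2 dehydrobromination of the 1,1-dibromoalkene gives the 1-bromoalkyne while the same reagent cleaves the C–SiMe3 and O–SiEt3 bonds, so the C1 terminal alkyne appears without any metalating base and the two diyne termini stay distinct.

Step 14
Reactants: 18 (1R,2R,3R,4R)-1,3-bis[4-(benzyloxy)phenyl]-4-[3,5-bis(benzyloxy)phenyl]-6-bromo-2-ethynylhex-5-yn-1-ol; 19 2-ethynyl-4,4,5,5-tetramethyl-1,3,2-dioxaborolane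
Product: 20 (R)-[4-(benzyloxy)phenyl]{(1R,2R,3R)-2-[4-(benzyloxy)phenyl]-3-[3,5-bis(benzyloxy)phenyl]-4-bromo-6-(4,4,5,5-tetramethyl-1,3,2-dioxaborolan-2-yl)-2,3-dihydro-1H-inden-1-yl}methanol
Conditions: Cp*RuCl(cod) (10 mol%), 19 (3 equiv), ClCH2CH2Cl, rt, slow addition of 18
Reagents that add atoms: none
Why: After loss of cod the Cp*RuCl fragment binds both alkynes of 18 and oxidative cyclisation gives a ruthenacyclopentatriene; this forms C3a–C7a and closes the five-membered carbocycle through the C1–C2–C3 tether. Alkyne 19 then inserts at the unsubstituted Ru–C7 end with its CH carbon on ruthenium, and reductive elimination from the ruthenacycloheptatriene forms C6–C7 and C4–C5, closing ring A as the arene by formal [2+2+2] cycloaddition. The closest known reaction type is the Cp*RuCl(cod)-catalysed cyclotrimerisation of unsymmetrical 1,6-diynes with terminal alkynes, which covers ethynylboronates as the monoalkyne and haloalkyne-terminated diynes. No stereocentre is created: C1, C2, C3 and the carbinol carbon are sp3 spectators on the tether, and the neutral catalyst at room temperature has no means to epimerise them. The selectivity needed is regiochemical, boron at C6 meta to bromine at C4, and the bromine cap secures it because the boryl group of the incoming alkyne turns away from both the Cp* ligand and the substituted α-carbon, the bias that gives meta products from other terminus-substituted diynes. Excess 19 and slow addition of 18 should favour cross-trimerisation over diyne dimerisation.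

Step 15
Reactants: 20 (R)-[4-(benzyloxy)phenyl]{(1R,2R,3R)-2-[4-(benzyloxy)phenyl]-3-[3,5-bis(benzyloxy)phenyl]-4-bromo-6-(4,4,5,5-tetramethyl-1,3,2-dioxaborolan-2-yl)-2,3-dihydro-1H-inden-1-yl}methanol
Product: 21 (R)-[4-(benzyloxy)phenyl]{(1R,2R,3R)-2-[4-(benzyloxy)phenyl]-3-[3,5-bis(benzyloxy)phenyl]-4,6-bis(4,4,5,5-tetramethyl-1,3,2-dioxaborolan-2-yl)-2,3-dihydro-1H-inden-1-yl}methanol
Conditions: B2pin2 (1.5 equiv), Pd(dppf)Cl2 (5 mol%), KOAc (3 equiv), 1,4-dioxane, 90 °C
Reagents that add atoms: bis(pinacolato)diboron, CC1(C)OB(OC1(C)C)B1OC(C)(C)C(C)(C)O1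
Why: Miyaura borylation converts C4–Br into C4–B by oxidative addition, acetate-assisted transmetalation and reductive elimination, and acetate is too weak a base to trigger Suzuki coupling with the C6 boronate.

Step 16
Reactants: 21 (R)-[4-(benzyloxy)phenyl]{(1R,2R,3R)-2-[4-(benzyloxy)phenyl]-3-[3,5-bis(benzyloxy)phenyl]-4,6-bis(4,4,5,5-tetramethyl-1,3,2-dioxaborolan-2-yl)-2,3-dihydro-1H-inden-1-yl}methanol
Product: 22 (1R,2R,3R)-1-{(R)-[4-(benzyloxy)phenyl](hydroxy)methyl}-2-[4-(benzyloxy)phenyl]-3-[3,5-bis(benzyloxy)phenyl]-2,3-dihydro-1H-indene-4,6-diol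
Conditions: 30% aq. H2O2, 2 M NaOH, THF, 0 °C → rt
Reagents that add atoms: hydrogen peroxide, OO
Why: Oxidation of the arylboronates (hydroperoxide addition to boron, then 1,2-aryl migration) turns both C–B bonds into C–O bonds and places the ring A oxygens at C4 and C6.

Step 17
Reactants: 22 (1R,2R,3R)-1-{(R)-[4-(benzyloxy)phenyl](hydroxy)methyl}-2-[4-(benzyloxy)phenyl]-3-[3,5-bis(benzyloxy)phenyl]-2,3-dihydro-1H-indene-4,6-diol
Product: 23 (R)-[4-(benzyloxy)phenyl]{(1R,2R,3R)-4,6-bis(benzyloxy)-2-[4-(benzyloxy)phenyl]-3-[3,5-bis(benzyloxy)phenyl]-2,3-dihydro-1H-inden-1-yl}methanol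
Conditions: BnBr, K2CO3, DMF, rt
Reagents that add atoms: benzyl bromide, BrCc1ccccc1
Why: Williamson etherification: carbonate deprotonates only the phenols, so the secondary benzylic alcohol stays free for oxidation and the phenols are shielded from the oxidant.

Step 18
Reactants: 23 (R)-[4-(benzyloxy)phenyl]{(1R,2R,3R)-4,6-bis(benzyloxy)-2-[4-(benzyloxy)phenyl]-3-[3,5-bis(benzyloxy)phenyl]-2,3-dihydro-1H-inden-1-yl}methanol
Product: 24 [4-(benzyloxy)phenyl]{(1R,2R,3R)-4,6-bis(benzyloxy)-2-[4-(benzyloxy)phenyl]-3-[3,5-bis(benzyloxy)phenyl]-2,3-dihydro-1H-inden-1-yl}methanone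
Conditions: Dess–Martin periodinane, NaHCO3, CH2Cl2, 0 °C → rt
Reagents that add atoms: none
Why: Dess–Martin oxidation gives the aryl ketone under buffered, non-basic conditions, so the now acidic C1–H, trans to the C2 aryl group, should not epimerise.

Step 19
Reactants: 24 [4-(benzyloxy)phenyl]{(1R,2R,3R)-4,6-bis(benzyloxy)-2-[4-(benzyloxy)phenyl]-3-[3,5-bis(benzyloxy)phenyl]-2,3-dihydro-1H-inden-1-yl}methanone
Product: 25 (4-hydroxyphenyl)[(1R,2R,3R)-3-(3,5-dihydroxyphenyl)-4,6-dihydroxy-2-(4-hydroxyphenyl)-2,3-dihydro-1H-inden-1-yl]methanone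
Conditions: H2 (1 atm), 10% Pd/C, EtOAc–MeOH, rt
Reagents that add atoms: none
Why: Hydrogenolysis of the six aryl benzyl ethers is neutral and should be faster than reduction of the aryl ketone, so the phenols are freed without acid or base that could epimerise C1.

**Compound list**
1 | [4-(benzyloxy)phenyl]acetic acid | OC(=O)Cc1ccc(OCc2ccccc2)cc1 | starting material
2 | pentafluorophenyl [4-(benzyloxy)phenyl]acetate | O=C(Cc1ccc(OCc2ccccc2)cc1)Oc1c(F)c(F)c(F)c(F)c1F | intermediate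
3 | 3,5-bis(benzyloxy)benzaldehyde | O=Cc1cc(OCc2ccccc2)cc(OCc2ccccc2)c1 | starting material
4 | ethyl (2E)-3-[3,5-bis(benzyloxy)phenyl]prop-2-enoate | CCOC(=O)/C=C/c1cc(OCc2ccccc2)cc(OCc2ccccc2)c1 | intermediate
5 | (2E)-3-[3,5-bis(benzyloxy)phenyl]prop-2-en-1-ol | OC/C=C/c1cc(OCc2ccccc2)cc(OCc2ccccc2)c1 | intermediate
6 | tert-butyl (2E)-3-[3,5-bis(benzyloxy)phenyl]prop-2-en-1-yl carbonate | CC(C)(C)OC(=O)OC/C=C/c1cc(OCc2ccccc2)cc(OCc2ccccc2)c1 | intermediate
7 | pentafluorophenyl (2S,3R)-2-[4-(benzyloxy)phenyl]-3-[3,5-bis(benzyloxy)phenyl]pent-4-enoate | O=C(Oc1c(F)c(F)c(F)c(F)c1F)[C@H](c1ccc(OCc2ccccc2)cc1)[C@H](c1cc(OCc2ccccc2)cc(OCc2ccccc2)c1)C=C | intermediate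
8 | (2S,3R)-2-[4-(benzyloxy)phenyl]-3-[3,5-bis(benzyloxy)phenyl]-N-methoxy-N-methylpent-4-enamide | CON(C)C(=O)[C@H](c1ccc(OCc2ccccc2)cc1)[C@H](c1cc(OCc2ccccc2)cc(OCc2ccccc2)c1)C=C | intermediate
9 | (4S,5R)-4-[4-(benzyloxy)phenyl]-5-[3,5-bis(benzyloxy)phenyl]-1-(trimethylsilyl)hept-6-en-1-yn-3-one | C[Si](C)(C)C#CC(=O)[C@H](c1ccc(OCc2ccccc2)cc1)[C@H](c1cc(OCc2ccccc2)cc(OCc2ccccc2)c1)C=C | intermediate
10 | (3S,4S,5R)-4-[4-(benzyloxy)phenyl]-5-[3,5-bis(benzyloxy)phenyl]-1-(trimethylsilyl)hept-6-en-1-yn-3-ol | C[Si](C)(C)C#C[C@@H](O)[C@H](c1ccc(OCc2ccccc2)cc1)[C@H](c1cc(OCc2ccccc2)cc(OCc2ccccc2)c1)C=C | intermediate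
11 | (3S,4S,5R)-4-[4-(benzyloxy)phenyl]-5-[3,5-bis(benzyloxy)phenyl]-1-(trimethylsilyl)hept-6-en-1-yn-3-yl methanesulfonate | C[Si](C)(C)C#C[C@@H](OS(C)(=O)=O)[C@H](c1ccc(OCc2ccccc2)cc1)[C@H](c1cc(OCc2ccccc2)cc(OCc2ccccc2)c1)C=C | intermediate
12 | 4-(benzyloxy)benzaldehyde | O=Cc1ccc(OCc2ccccc2)cc1 | starting material
13 | ethyl{(M)-3-[4-(benzyloxy)phenyl]-4-[3,5-bis(benzyloxy)phenyl]-1-(trimethylsilyl)hexa-1,2,5-trien-1-yl}zinc (aryl-bearing carbons as in 11; zinc anti to the departed mesylate) | CC[Zn]C([Si](C)(C)C)=[C@]=C([H])[C@H](c1ccc(OCc2ccccc2)cc1)[C@H](c1cc(OCc2ccccc2)cc(OCc2ccccc2)c1)C=C | intermediate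
14 | (1R,2R,3R,4R)-1,3-bis[4-(benzyloxy)phenyl]-4-[3,5-bis(benzyloxy)phenyl]-2-[(trimethylsilyl)ethynyl]hex-5-en-1-ol | O[C@@H](c1ccc(OCc2ccccc2)cc1)[C@@H](C#C[Si](C)(C)C)[C@H](c1ccc(OCc2ccccc2)cc1)[C@H](c1cc(OCc2ccccc2)cc(OCc2ccccc2)c1)C=C | intermediate
15 | {[(1R,2R,3R,4R)-1,3-bis[4-(benzyloxy)phenyl]-4-[3,5-bis(benzyloxy)phenyl]-2-[(trimethylsilyl)ethynyl]hex-5-en-1-yl]oxy}triethylsilane | CC[Si](CC)(CC)O[C@@H](c1ccc(OCc2ccccc2)cc1)[C@@H](C#C[Si](C)(C)C)[C@H](c1ccc(OCc2ccccc2)cc1)[C@H](c1cc(OCc2ccccc2)cc(OCc2ccccc2)c1)C=C | intermediate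
16 | (2R,3S,4R,5R)-3,5-bis[4-(benzyloxy)phenyl]-2-[3,5-bis(benzyloxy)phenyl]-5-[(triethylsilyl)oxy]-4-[(trimethylsilyl)ethynyl]pentanal | CC[Si](CC)(CC)O[C@@H](c1ccc(OCc2ccccc2)cc1)[C@@H](C#C[Si](C)(C)C)[C@H](c1ccc(OCc2ccccc2)cc1)[C@H](c1cc(OCc2ccccc2)cc(OCc2ccccc2)c1)C=O | intermediate
17 | {[(1R,2R,3R,4S)-1,3-bis[4-(benzyloxy)phenyl]-4-[3,5-bis(benzyloxy)phenyl]-6,6-dibromo-2-[(trimethylsilyl)ethynyl]hex-5-en-1-yl]oxy}triethylsilane | CC[Si](CC)(CC)O[C@@H](c1ccc(OCc2ccccc2)cc1)[C@@H](C#C[Si](C)(C)C)[C@H](c1ccc(OCc2ccccc2)cc1)[C@H](c1cc(OCc2ccccc2)cc(OCc2ccccc2)c1)C=C(Br)Br | intermediate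
18 | (1R,2R,3R,4R)-1,3-bis[4-(benzyloxy)phenyl]-4-[3,5-bis(benzyloxy)phenyl]-6-bromo-2-ethynylhex-5-yn-1-ol | O[C@@H](c1ccc(OCc2ccccc2)cc1)[C@@H](C#C)[C@H](c1ccc(OCc2ccccc2)cc1)[C@H](c1cc(OCc2ccccc2)cc(OCc2ccccc2)c1)C#CBr | intermediate
19 | 2-ethynyl-4,4,5,5-tetramethyl-1,3,2-dioxaborolane (ethynylboronic acid pinacol ester) | C#CB1OC(C)(C)C(C)(C)O1 | starting material
20 | (R)-[4-(benzyloxy)phenyl]{(1R,2R,3R)-2-[4-(benzyloxy)phenyl]-3-[3,5-bis(benzyloxy)phenyl]-4-bromo-6-(4,4,5,5-tetramethyl-1,3,2-dioxaborolan-2-yl)-2,3-dihydro-1H-inden-1-yl}methanol | O[C@@H](c1ccc(OCc2ccccc2)cc1)[C@H]1c2cc(B3OC(C)(C)C(C)(C)O3)cc(Br)c2[C@@H](c2cc(OCc3ccccc3)cc(OCc3ccccc3)c2)[C@H]1c1ccc(OCc2ccccc2)cc1 | intermediate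
21 | (R)-[4-(benzyloxy)phenyl]{(1R,2R,3R)-2-[4-(benzyloxy)phenyl]-3-[3,5-bis(benzyloxy)phenyl]-4,6-bis(4,4,5,5-tetramethyl-1,3,2-dioxaborolan-2-yl)-2,3-dihydro-1H-inden-1-yl}methanol | O[C@@H](c1ccc(OCc2ccccc2)cc1)[C@H]1c2cc(B3OC(C)(C)C(C)(C)O3)cc(B3OC(C)(C)C(C)(C)O3)c2[C@@H](c2cc(OCc3ccccc3)cc(OCc3ccccc3)c2)[C@H]1c1ccc(OCc2ccccc2)cc1 | intermediate
22 | (1R,2R,3R)-1-{(R)-[4-(benzyloxy)phenyl](hydroxy)methyl}-2-[4-(benzyloxy)phenyl]-3-[3,5-bis(benzyloxy)phenyl]-2,3-dihydro-1H-indene-4,6-diol | O[C@@H](c1ccc(OCc2ccccc2)cc1)[C@H]1c2cc(O)cc(O)c2[C@@H](c2cc(OCc3ccccc3)cc(OCc3ccccc3)c2)[C@H]1c1ccc(OCc2ccccc2)cc1 | intermediate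
23 | (R)-[4-(benzyloxy)phenyl]{(1R,2R,3R)-4,6-bis(benzyloxy)-2-[4-(benzyloxy)phenyl]-3-[3,5-bis(benzyloxy)phenyl]-2,3-dihydro-1H-inden-1-yl}methanol | O[C@@H](c1ccc(OCc2ccccc2)cc1)[C@H]1c2cc(OCc3ccccc3)cc(OCc3ccccc3)c2[C@@H](c2cc(OCc3ccccc3)cc(OCc3ccccc3)c2)[C@H]1c1ccc(OCc2ccccc2)cc1 | intermediate
24 | [4-(benzyloxy)phenyl]{(1R,2R,3R)-4,6-bis(benzyloxy)-2-[4-(benzyloxy)phenyl]-3-[3,5-bis(benzyloxy)phenyl]-2,3-dihydro-1H-inden-1-yl}methanone | O=C(c1ccc(OCc2ccccc2)cc1)[C@H]1c2cc(OCc3ccccc3)cc(OCc3ccccc3)c2[C@@H](c2cc(OCc3ccccc3)cc(OCc3ccccc3)c2)[C@H]1c1ccc(OCc2ccccc2)cc1 | intermediate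
25 | (4-hydroxyphenyl)[(1R,2R,3R)-3-(3,5-dihydroxyphenyl)-4,6-dihydroxy-2-(4-hydroxyphenyl)-2,3-dihydro-1H-inden-1-yl]methanone | O=C(c1ccc(O)cc1)[C@H]1c2cc(O)cc(O)c2[C@@H](c2cc(O)cc(O)c2)[C@H]1c1ccc(O)cc1 | target

**Step count**
Total: 19 steps. Longest linear sequence: 18 steps (from 3 through steps 2 to 19); step 1 is the only side branch.

**Steps most likely to fail**

Step 14. Bromine is a small steering group, so some of the boryl alkyne may enter next to C4, and the diyne may be consumed by homo-dimerisation or by carbon–bromine activation at ruthenium. The fallback changes the cap and the way it is made, moving to the iodoalkyne-terminated diyne class that is documented for this catalyst and steers more strongly. It sets out from 17: n-BuLi (2.1 equiv, THF, −78 °C) followed by iodine should give, through the lithium acetylide, the silyl-protected iodoalkyne F1. Fluoride (n-Bu4NF, THF, 0 °C) would then free both the terminal alkyne and the carbinol to give the iodo diyne F2. Cyclotrimerisation of this with 19 under Cp*RuCl(cod) should deliver the 4-iodo-6-boryl indane carbinol F3, and Miyaura borylation of the aryl iodide brings the material back to the route at 21.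

Step 9. The transient allenylzinc is congested and may add slowly to the aromatic aldehyde, so that ethyl transfer from Et2Zn to 12, protonation to the allene, or leakage of the allene configuration (loss of C1 integrity) can compete. The fallback replaces the transient organozinc by an isolable allenylboronate. It sets out from 10: ClCO2Me and pyridine should give the propargylic methyl carbonate F4. Monovalent copper catalysis (CuO-t-Bu, Xantphos, B2pin2, THF) would then deliver boron anti to the leaving group to give the allenylboronate F5. Heating this with 12 in toluene should effect propargylboration through the same closed six-membered transition state, returning to the route at 14 with C1 again set by net inversion.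

Step 19. Removal of six benzyl groups is slow, and during that time the aryl ketone may be reduced to the benzylic alcohol or methylene, or the cis C1 centre may epimerise on prolonged contact with the catalyst. The fallback is non-reductive: from 24, BCl3 with pentamethylbenzene as cation scavenger (CH2Cl2, −78 °C, methanol quench) should cleave all six aryl benzyl ethers by Lewis-acid dealkylation and give 25 directly, without any new intermediate.

**Further compounds**
F1 | step 14 | {[(1R,2R,3R,4R)-1,3-bis[4-(benzyloxy)phenyl]-4-[3,5-bis(benzyloxy)phenyl]-6-iodo-2-[(trimethylsilyl)ethynyl]hex-5-yn-1-yl]oxy}triethylsilane | CC[Si](CC)(CC)O[C@@H](c1ccc(OCc2ccccc2)cc1)[C@@H](C#C[Si](C)(C)C)[C@H](c1ccc(OCc2ccccc2)cc1)[C@H](c1cc(OCc2ccccc2)cc(OCc2ccccc2)c1)C#CI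
F2 | step 14 | (1R,2R,3R,4R)-1,3-bis[4-(benzyloxy)phenyl]-4-[3,5-bis(benzyloxy)phenyl]-2-ethynyl-6-iodohex-5-yn-1-ol | O[C@@H](c1ccc(OCc2ccccc2)cc1)[C@@H](C#C)[C@H](c1ccc(OCc2ccccc2)cc1)[C@H](c1cc(OCc2ccccc2)cc(OCc2ccccc2)c1)C#CI
F3 | step 14 | (R)-[4-(benzyloxy)phenyl]{(1R,2R,3R)-2-[4-(benzyloxy)phenyl]-3-[3,5-bis(benzyloxy)phenyl]-4-iodo-6-(4,4,5,5-tetramethyl-1,3,2-dioxaborolan-2-yl)-2,3-dihydro-1H-inden-1-yl}methanol | O[C@@H](c1ccc(OCc2ccccc2)cc1)[C@H]1c2cc(B3OC(C)(C)C(C)(C)O3)cc(I)c2[C@@H](c2cc(OCc3ccccc3)cc(OCc3ccccc3)c2)[C@H]1c1ccc(OCc2ccccc2)cc1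
F4 | step 9 | (3S,4S,5R)-4-[4-(benzyloxy)phenyl]-5-[3,5-bis(benzyloxy)phenyl]-1-(trimethylsilyl)hept-6-en-1-yn-3-yl methyl carbonate | C[Si](C)(C)C#C[C@@H](OC(=O)OC)[C@H](c1ccc(OCc2ccccc2)cc1)[C@H](c1cc(OCc2ccccc2)cc(OCc2ccccc2)c1)C=C
F5 | step 9 | 2-{(P)-3-[4-(benzyloxy)phenyl]-4-[3,5-bis(benzyloxy)phenyl]-1-(trimethylsilyl)hexa-1,2,5-trien-1-yl}-4,4,5,5-tetramethyl-1,3,2-dioxaborolane (aryl-bearing carbons as in 10; boron anti to the departed carbonate) | C[Si](C)(C)C(B1OC(C)(C)C(C)(C)O1)=[C@@]=C([H])[C@H](c1ccc(OCc2ccccc2)cc1)[C@H](c1cc(OCc2ccccc2)cc(OCc2ccccc2)c1)C=C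
F0 | step 19 | none | none
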